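Start from Thursday's run: its solid substrate fell to 55.5% of the charge by 4.00 min, a loss of 1.33 mM min⁻¹. Sunday's run, at 3.83 times that charge, loses 1.43 mM min⁻¹. So treat the loss as zero-order: one flux, whatever the charge.

| flask | solid substrate | remark | time |
|---|---|---|---|
| Monday's | 2.4 mM | run made earlier |  |
| Thursday's | 12 mM | run made earlier |  |
| Sunday's | 46 mM | run made earlier |  |
| ash | 2.0 mM |  | 6.0 min |
| elm | 6.0 mM |  | 6.0 min |
| larch | 20 mM |  | 6.0 min |
| oak | 60 mM |  | 6.0 min |

| run | time / min | target / % | solid substrate / % |
|---|---|---|---|
| Monday's | 0.833 | 7.9 | 45.4 |
| Monday's | 1.50 | 16.4 | 6.9 |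
| Monday's | 2.50 | 23.9 | 1.4 |
| Monday's | 3.00 | 24.0 | 0.1 |
| Monday's | 4.00 | 22.3 | 0 |
| Thursday's | 0.833 | 1.0 | 88.8 |
| Thursday's | 1.50 | 3.5 | 81.9 |
| Thursday's | 2.50 | 4.7 | 71.3 |
| Thursday's | 3.00 | 7.5 | 65.5 |
| Thursday's | 4.00 | 10.9 | 55.5 |
| Sunday's | 0.417 | 0 | 98.2 |
| Sunday's | 1.00 | 0 | 98.0 |
| Sunday's | 2.00 | 1.7 | 95.1 |
| Sunday's | 3.00 | 1.0 | 91.2 |
| Sunday's | 4.00 | 4.0 | 87.6 |

(standard deviation of a reading: 1 percentage point)

- percent here means solid substrate units held: one idle adduct counts as two
- what is said of target includes idle adduct
- solid substrate is a solid; its amount is given per volume of the solution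
- reactions considered so far: starting material <-> third isomer; starting material <-> isomer of the product; starting material <-> target; starting material -> decomposition product; starting material + target <-> idle adduct; solid substrate <-> starting material
- at the start none of the solid substrate is in solution
- in an amount of target, one idle adduct counts as one target
- "hardly changes" means that all values lie within two and a half points (for a concentration: within two and a half percent of the largest)

- amount of target at the end, in percent of the solid substrate charged for ash, elm, larch, oak, in this order
- the shape of the row from first to last (rises, then falls / falls, then rises / falls all the way / hardly changes / rises all the way)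

Multiply the flux by 6.0 min to get 8.01 mM. Call this the clearing charge, the charge that the flux just delivers into solution in that time. Above it, with the flux held, reckon the fraction dissolved as clearing charge over charge.

Now go to logarithms. With the flux held, each power of ten of charge takes one power of ten off that fraction. Larch lies 0.397 decades above the clearing charge and oak 0.875, so reckon that larch dissolves 40.0% and oak 13.3%.

Next, turn dissolved material into target. Monday's run reads 24.0% at 3.00 min with 0.1% of its solid left, a share of 24.0%. That gives larch 9.60% and oak 3.19%.

This share is the weak link: Monday's reading has 0.1% of its solid left, while larch and oak are reckoned to dissolve 40.0% and 13.3% and so still to hold solid at the asked time. Reforge it from Thursday's run, which still reads 55.5% of solid at 4.00 min: 10.9% of target on the dissolved fraction is a share of 24.5%. Larch becomes 9.80% and oak 3.26%.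

Reckon that elm clears in 4.49 min, sooner than the asked time, so give it the full share, 24.5%. Reckon that ash clears in 1.50 min and then ages. Extend Monday's fall from 24.0% to 22.3% and ash ends near 18.9%. Commit to a row that rises, then falls.

The forecast reads 20%, 22.5%, 10% and 3.4%, shape rises, then falls, on the ground that “dissolution is effectively zero-order”. At elm it lies 2 percentage points below this reckoning.

The flask gives 17.6%, 22.1%, 7.91% and 2.64%, shape rises, then falls. The forecast's row is within the tolerance and its shape is right.

    starting material ⇌ third isomer (K = 1.70, k = 0.00359 s⁻¹)
    starting material ⇌ isomer of the product (K = 2.60, k = 0.00145 s⁻¹)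
    starting material ⇌ target (K = 0.500, k = 0.00730 s⁻¹)
    starting material → decomposition product (k = 5.06 × 10⁻⁶ s⁻¹)
    starting material + target ⇌ idle adduct, settled at all times (K = 150 L mol⁻¹)
    solid substrate ⇌ starting material, rate k6*(cs6 - [starting material]) while solid is left; crystals form when [starting material] > cs6 (solubility = 6.60 mM, k = 0.00432 s⁻¹)

Hold the clearing charge against larch and then oak: at 6.00 min larch's solid substrate stands at 63.0%, so 37.0% has dissolved against the reckoned 40.0%, and oak's stands at 87.7%, so 12.3% has dissolved against 13.3%. The row turns at 6.6 mM, lower than the clearing charge of 8.01 mM, and the amount of target at the end there is 22.3% of the charge.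

Readings and results come from a simulation for an exercise, and the scatter is random.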